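**Retrosynthetic overview**
1. Target 7 ⇒ 6: cleavage of the two aryl methyl ethers (last step).
2. 6 ⇒ 2 + 3: C1'–aryl bond by decarboxylative arylation of a C18 hydroxy acid; the carboxyl carbon is excised, leaving the C17 chain.
3. 2 ⇒ 1: C16–O bond by site- and enantioselective ω-2 C–H hydroxylation of oleic acid; this is the key step and sets the only stereocentre.
4. Rings: none is formed; the benzene ring is bought in 3 and the Z-alkene in 1.

Assumption: the target SMILES is read as (8Z,15S); the P450 variant of step 1 is a catalyst still to be obtained by directed evolution and is the one proposed new element.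

**Step 1**
Reactants: 1 oleic acid [(9Z)-octadec-9-enoic acid]
Product: 2 (9Z,16S)-16-hydroxyoctadec-9-enoic acid
Conditions: evolved P450 BM3 (CYP102A1) variant (E. coli lysate, ca. 0.1 mol %), air (O2), NADP+ (cat.), glucose dehydrogenase, D-glucose (1.5 equiv), catalase, KPi pH 8.0, 2 % DMSO, 25 °C, stopped at ca. 90 % conversion; then pH 3, EtOAc
Reagents that add atoms: dioxygen, O=O
Why: Proposed new method: a laboratory-evolved self-sufficient P450 BM3 variant that keeps the Arg47/Tyr51 carboxylate anchor (fixing the chain register so that C15–C17 reach the haem) but has a reshaped distal pocket (libraries at Phe87, Ala328, Ala82, Val78, Ile263, Leu437) that holds C16 over the ferryl oxygen with its pro-S hydrogen exposed, so that Compound I abstracts H-16(pro-S) and oxygen rebound with retention gives the (16S)-alcohol while the C9=C10 alkene sits 6–7 carbons up the access channel and is not epoxidised; the closest known reaction type is P450 monooxygenase C–H hydroxylation (HAT/oxygen rebound) as in wild-type BM3 sub-terminal (ω-1/ω-2/ω-3) hydroxylation of long-chain fatty acids, oleic acid included, which gives regioisomer mixtures mainly of the (R) series, so the ω-2-specific, (S)-selective catalyst is what is new.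

**Step 2**
Reactants: 2 (9Z,16S)-16-hydroxyoctadec-9-enoic acid; 3 (3,5-dimethoxyphenyl)magnesium chloride (commercial THF solution)
Product: 6 (3S,9Z)-17-(3,5-dimethoxyphenyl)heptadec-9-en-3-ol, via arylzinc chloride 4 (not isolated), via NHPI ester 5 (not isolated)
Conditions: (i) 3 (3 equiv), ZnCl2 (3 equiv), THF, 0 °C → rt; (ii) 2, N-hydroxyphthalimide (1.05 equiv), DIC (1.1 equiv), CH2Cl2, 0 °C → rt (no DMAP), filter, evaporate; (iii) crude 5, Fe(acac)3 (10 mol %), dppBz (12 mol %), then 4, THF, 0 °C → rt, 1 h; aq. NH4Cl
Reagents that add atoms: none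
Why: Fe-catalysed decarboxylative Negishi-type arylation of a redox-active N-acyloxyphthalimide ester: single-electron reduction of 5 releases CO2 and the primary C17 radical, which is captured at aryl–iron and reductively eliminated; primary fatty-acid esters of this kind are good substrates, the remote Z-alkene cannot cyclise competitively (8-membered), the stereocentre is not involved, and protonolysis of ArZnCl by a secondary alcohol is slow compared with the coupling.

**Step 3**
Reactants: 6 (3S,9Z)-17-(3,5-dimethoxyphenyl)heptadec-9-en-3-ol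
Product: 7 Hansfordiol G, 5-[(8Z,15S)-15-hydroxyheptadec-8-en-1-yl]benzene-1,3-diol
Conditions: BBr3 (5 equiv), CH2Cl2, −78 → 0 °C, 3 h; ice/H2O
Reagents that add atoms: none
Why: Lewis-acid aryl methyl ether cleavage (BBr3 O-demethylation): bromide attacks the O-methyl carbon of the ArO(Me)–BBr2 adduct (SN2 at methyl), so no bond to C15 is broken, the secondary alcohol is only masked as a borate that hydrolyses on work-up, and the isolated Z-alkene survives if the mixture is kept at or below 0 °C.

**Compound list**
1 | oleic acid, (9Z)-octadec-9-enoic acid | CCCCCCCC/C=C\CCCCCCCC(=O)O | starting material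
2 | (9Z,16S)-16-hydroxyoctadec-9-enoic acid | CC[C@H](O)CCCCC/C=C\CCCCCCCC(=O)O | intermediate
3 | (3,5-dimethoxyphenyl)magnesium chloride | COc1cc(OC)cc([Mg]Cl)c1 | starting material
4 | (3,5-dimethoxyphenyl)zinc chloride | COc1cc(OC)cc([Zn]Cl)c1 | intermediate
5 | 1,3-dioxoisoindolin-2-yl (9Z,16S)-16-hydroxyoctadec-9-enoate (NHPI ester of 2) | CC[C@H](O)CCCCC/C=C\CCCCCCCC(=O)ON1C(=O)c2ccccc2C1=O | intermediate
6 | (3S,9Z)-17-(3,5-dimethoxyphenyl)heptadec-9-en-3-ol | CC[C@H](O)CCCCC/C=C\CCCCCCCc1cc(OC)cc(OC)c1 | intermediate
7 | Hansfordiol G, 5-[(8Z,15S)-15-hydroxyheptadec-8-en-1-yl]benzene-1,3-diol | CC[C@H](O)CCCCC/C=C\CCCCCCCc1cc(O)cc(O)c1 | target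

**Step count**
Total steps: 3. Longest linear sequence: 3 (1 → 2 → 6 → 7).

**Steps most likely to fail**

Step 1 (the proposed new hydroxylation) is the most likely to fail. No variant may combine ω-2 specificity with the (S) sense; over-oxidation to the 16-ketone and 9,10-epoxidation are the other risks. The fallback uses known chemistry only, sets out from 3 and comes back to the route at 6. Copper-catalysed coupling (Li2CuCl4 cat., THF, 0 °C) of 3 with 9-bromonon-1-ene gives 1,3-dimethoxy-5-(non-8-en-1-yl)benzene F1. CuI-catalysed opening of commercial (S)-2-ethyloxirane at its CH2 by hex-5-enylmagnesium bromide (THF, −30 °C) gives (S)-dec-9-en-3-ol F2, the stereocentre coming from the epoxide. Z-selective cross-metathesis of F1 with F2 (3 equiv) using a cyclometalated ruthenium nitrato catalyst (THF, 35 °C, ethene removed) gives 6, and step 3 follows.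

Step 2 is the second risk. The free C16 hydroxyl may acylate on 5 as its zinc alkoxide, and the electron-rich arylzinc may couple sluggishly. The fallback sets out from 2 and comes back at 6. Ester 5 is isolated and submitted to copper-catalysed decarboxylative borylation (B2pin2, Cu(acac)2, LiOH·H2O, MgCl2, dioxane/DMF, rt) to give (3S,9Z)-17-(4,4,5,5-tetramethyl-1,3,2-dioxaborolan-2-yl)heptadec-9-en-3-ol F3. B-alkyl Suzuki–Miyaura coupling of F3 with 1-bromo-3,5-dimethoxybenzene (Pd(OAc)2, RuPhos, K3PO4, toluene/H2O, 90 °C) then gives 6.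

Step 3 is the third risk. HBr formed from the alcohol and BBr3 may add to or isomerise the alkene, and the C15 borate may go on to the bromide. The fallback sets out from 2 and comes back at 7, replacing methyl by silyl protection. 5-Bromoresorcinol is silylated (TBSCl, imidazole, DMF) to 1-bromo-3,5-bis(tert-butyldimethylsilyloxy)benzene F4. Magnesium insertion in the presence of LiCl and ZnCl2 (THF, rt) gives [3,5-bis(tert-butyldimethylsilyloxy)phenyl]zinc chloride F5. Coupling of F5 with 5 (made from 2 as in step 2) under the same iron catalysis gives (3S,9Z)-17-[3,5-bis(tert-butyldimethylsilyloxy)phenyl]heptadec-9-en-3-ol F6, and TBAF (THF, 0 °C) releases 7.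

**Further compounds**
F1 | step 1 | 1,3-dimethoxy-5-(non-8-en-1-yl)benzene | C=CCCCCCCCc1cc(OC)cc(OC)c1
F2 | step 1 | (S)-dec-9-en-3-ol | CC[C@H](O)CCCCCC=C
F3 | step 2 | (3S,9Z)-17-(4,4,5,5-tetramethyl-1,3,2-dioxaborolan-2-yl)heptadec-9-en-3-ol | CC[C@H](O)CCCCC/C=C\CCCCCCCB1OC(C)(C)C(C)(C)O1
F4 | step 3 | 1-bromo-3,5-bis(tert-butyldimethylsilyloxy)benzene | CC(C)(C)[Si](C)(C)Oc1cc(Br)cc(O[Si](C)(C)C(C)(C)C)c1
F5 | step 3 | [3,5-bis(tert-butyldimethylsilyloxy)phenyl]zinc chloride | CC(C)(C)[Si](C)(C)Oc1cc([Zn]Cl)cc(O[Si](C)(C)C(C)(C)C)c1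
F6 | step 3 | (3S,9Z)-17-[3,5-bis(tert-butyldimethylsilyloxy)phenyl]heptadec-9-en-3-ol | CC[C@H](O)CCCCC/C=C\CCCCCCCc1cc(O[Si](C)(C)C(C)(C)C)cc(O[Si](C)(C)C(C)(C)C)c1
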